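**Compound numbers used throughout:** 1 (−)-caryophyllene oxide; 2 alkylborane; 3 primary alcohol; 4 aldehyde; 5 acid; 6 methyl ester; 7 tetrabromomethane; 8 lithium enolate; 9 α-bromo ester; 10 Z enoate; 11 E enoate; 12 lithium dienolate; 13 α-selenide; 14 selenoxide; 15 selenenate; 16 γ-hydroxy enoate; 17 Z oxo enoate; 18 E oxo enoate; 19 alkoxy catecholborane; 20 (3R)-hydroxy ester; 21 lithium carboxylate; 22 hydroxy acid; 23 benzoyl chloride; 24 mixed anhydride; 25 target.

**Atom locants (target numbering, also used for the bicyclic compounds 1–9):** C1 carries the carboxyl carbon C15; C2 is the alkene CH; C3 the benzoyloxy carbon; C4 is CMe2; C5–C7 are CH2; C8 is the methyl-bearing epoxide carbon; C9 the epoxide CH; C10 and C11 are CH2.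

**Assumptions:**
- The SMILES of 1 is the natural (−) enantiomer. Its epoxide is (8R,9R) in these locants, the same absolute configuration as in 25.
- The configuration at C1 in 2–6 is immaterial, because C1 becomes an enolate carbon and then a planar radical. Compounds 2–6 are written without a descriptor at C1, and 9 is drawn as one epimer.
- In step 9 the fully substituted C4 flank of the ketone is taken as the larger group for the oxazaborolidine.

## Analysis of the target

The target 25 is a humulane-type sesquiterpenoid acid built on a single eleven-membered carbocycle C1–C11. It carries the carboxyl group C15 on C1, a trisubstituted C1=C2 double bond, a benzoate on C3, a gem-dimethyl group on C4 and a trisubstituted epoxide across C8–C9 with a methyl group on C8. There are three stereocentres, C3 (R), C8 (R) and C9 (R). The two epoxide carbons are adjacent and trans-related, whereas C3 is four ring bonds away from either of them and cannot be expected to take its configuration from them. The double bond is E, which means that the ring carbons C3 and C11 are cis and the carboxyl group is trans to C3; the Z isomer of any C3-hydroxy intermediate could close to a butenolide. The sensitive groups are the acid-labile epoxide, which sits across the ring from a free carboxylic acid, and the allylic benzoate γ to the carboxyl group, which does not survive ester hydrolysis. The difficulty lies in making a medium ring, in the congested C3–C4 junction between a carbinol and a quaternary carbon, and in controlling a remote stereocentre. The strategy rests on the observation that the C8–C9 epoxide with its methyl group, the C4 gem-dimethyl group and all fifteen skeletal carbons are already present in (−)-caryophyllene oxide 1. In 1 an extra C2–C5 bond closes a cyclobutane (C2, C3, C4, C5) across the future eleven-membered ring, so that cutting this one bond uncovers the ring.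

## Retrosynthetic reasoning

**25 to 22 and 23 (C3–O acyl bond).** The benzoate is put on last, because it is allylic and would not survive the ester hydrolysis that frees C15. The forward step has to acylate a neopentylic alcohol next to a free acid. The acid is allowed to form the mixed anhydride 24, which water cleaves again. The E geometry of 22 rules out lactonisation.

**22 to 20 to 18 (O–methyl bond of the ester, then the C3–H bond).** The C3 stereocentre is traced to the planar ketone 18. This is chosen because C3 is too remote from C8 and C9 for substrate control, so a reagent-controlled hydride delivery is the safer way to set it. The ketone stage also offers the one place where the C1=C2 geometry can be settled thermodynamically (17 to 18), since the ketone and ester prefer to be trans across the double bond.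

**18 to 16 to 13 to 11 (C3–O bond).** The C3 oxygen is removed by reversing a [2,3]-sigmatropic shift, which turns the C3–O bond of 16 into the C1–Se bond of 13. Selenide 13 comes from the dienolate 12 of enoate 11. This path is chosen because only the C3 hydrogens of 11 are vinylogously acidic, so the site of oxygenation is fixed by the enolate chemistry. An ene-type allylic oxidation would be expected to attack C11 instead. The forward sequence must deliver oxygen to C3; it need not control the C3 configuration or the alkene geometry, which are corrected at 18 and 20.

**11 to 9 (the C2–C5 bond, key disconnection).** Re-forming the C2–C5 bond of the macrocycle leads back to the bicyclic α-bromo ester 9, in which the eleven-membered ring is bridged by a cyclobutane. The cut is made here because this bond is the only difference between the carbon skeleton of 11 and that of 1. Its cleavage forms no skeletal bond and no stereocentre, and it leaves the epoxide untouched. The forward reaction must generate a radical at C1 and let it break C2–C5 rather than C2–C3, before the radical is reduced.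

**9 to 6 and 7, then to 5, 3 and 1 (C1–Br bond and the oxidation level of C15).** The bromine comes from 7 through the ester enolate 8. The ester 6 is reached from 1 by anti-Markovnikov hydration of the exocyclic methylene and oxidation of the resulting primary alcohol 3 through 5. Nothing in this part makes or breaks a skeletal bond, so the risk of the route is concentrated in the ring opening.

## Alternatives that were turned down

**Alternative 1:** Grob fragmentation of a six–seven fused bicycle.
- Disconnection: the C3 carbonyl and an E C8=C9 double bond are traced to a C3–C8 σ bond, which hides the ring in the bicyclic hydroxy mesylate A2 (tertiary alcohol at C3, methyl at C8, mesylate at C9).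
- Forward key step: KN(SiMe3)2 deprotonates the C3 alcohol, and the alkoxide expels the antiperiplanar mesylate with cleavage of C3–C8 to give the eleven-membered dienone A1.
- For: the fragmentation is concerted and stereospecific, fixes the alkene geometry from the relative configuration of A2, and opens the ring without any entropic penalty. As a ring-forming event it is more predictable than a radical scission that must compete with reduction.
- Against: A1 is achiral. All three stereocentres of 25 would have to be installed afterwards by two independent reagent-controlled reactions: an asymmetric epoxidation of an unfunctionalised trisubstituted alkene in a flexible medium ring, and a ketone reduction. C15 would have to be raised from a silyl ether to the acid, and A2, with three defined centres, would have to be built from scratch.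
- Comparison: the chosen route gives up some certainty in the key step, but takes C8, C9, the gem-dimethyl group and every carbon from 1 and has to control only C3.

**Alternative 2:** Nickel-mediated allyl–allyl coupling.
- Disconnection: the C10–C11 bond, leading to the acyclic bis(allylic bromide) A4, which already carries the C3 benzoate.
- Forward key step: Ni(cod)2 (zerovalent nickel) at high dilution inserts into both C–Br bonds and couples the two primary termini to give the macrocyclic diene A3.
- For: the plan is convergent, and C3 with its benzoate is set in an open chain where reagent control is straightforward. On this point it is stronger than the chosen route, which oxygenates C3 late.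
- Against: one allyl unit is a 2-(bromomethyl)acrylate and the other a prenyl-type bromide, so head-to-tail coupling, oligomerisation and syn/anti isomerisation of the allyl-nickel intermediates threaten regiochemistry and both alkene geometries. The allylic benzoate γ to the ester can itself be ionised by zerovalent nickel. The epoxide would still have to be placed on C8=C9 of A3 on the correct face relative to a remote centre.
- Comparison: the chosen route closes no ring against entropy and has the epoxide in place from the start.

**Alternative 3:** Chromium-mediated reverse-prenyl allylation.
- Disconnection: the C3–C4 bond, leading to the epoxy aldehyde A6 with an allylic bromide spanning C4–C6.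
- Forward key step: catalytic CrCl2 (divalent chromium) with Mn, Me3SiCl and a chiral bis(oxazoline) converts the bromide into an allylchromium, which adds through its fully substituted terminus C4 to the C3 aldehyde to give the macrocyclic dienol A5.
- For: one step would create the quaternary C4, the C3 carbinol under catalyst control, and the ring, with the C3 oxygen already present. On this point it is stronger than the chosen route, which spends four steps on C3.
- Against: the ring would be closed at the most congested bond of the molecule through an ordered transition state. The aldehyde of A6 is a 4-oxo-enoate, a strong conjugate acceptor that low-valent chromium can reduce. Attack through the other allyl terminus would give a larger ring. The catalyst would have to override the resident epoxide centres. The epoxide of A6 would have to be made enantioselectively in an open chain, and A5 carries a surplus C5=C6 double bond to be hydrogenated selectively next to the enoate.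
- Comparison: the chosen route needs no asymmetric epoxidation and no selective hydrogenation, and reaches its key-step precursor in four routine steps.

Key step: step 5

## Route

Step 1
Reactants: 1 (−)-caryophyllene oxide
Product: 3 primary alcohol (CH2OH on C1; C1 epimers; rest of 1 unchanged), via B-alkyl-9-BBN borane 2 (not isolated)
Conditions: 9-BBN (9-borabicyclo[3.3.1]nonane), THF, 0 °C to rt; then NaOH (aq), H2O2, 0 °C to rt
Reagents that add atoms: hydrogen peroxide, OO
Why: Anti-Markovnikov hydroboration–oxidation of the 1,1-disubstituted exocyclic alkene places boron and then oxygen on C15; 9-BBN does not reduce the epoxide at room temperature and alkaline peroxide leaves it intact. The new centre at C1 is not controlled and need not be, since it is erased in steps 4 and 5.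

Step 2
Reactants: 3 primary alcohol
Product: 5 carboxylic acid (CO2H on C1; C1 epimers), via aldehyde 4 (not isolated)
Conditions: TEMPO (2,2,6,6-tetramethylpiperidin-1-oxyl, cat.), NaOCl (cat.), NaClO2, MeCN/phosphate buffer pH 6.7, 35 °C
Reagents that add atoms: sodium chlorite, [Na+].[O-]Cl=O
Why: Oxoammonium oxidation of the alcohol to the aldehyde and chlorite oxidation of the aldehyde to the acid run in one flask (TEMPO/chlorite oxidation); the near-neutral buffer should spare the trisubstituted epoxide, and no alkene is left for hypochlorite to attack.

Step 3
Reactants: 5 carboxylic acid
Product: 6 methyl ester (CO2Me on C1; C1 epimers)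
Conditions: Me3SiCHN2, PhMe/MeOH, 0 °C
Reagents that add atoms: (trimethylsilyl)diazomethane, C[Si](C)(C)C=[N+]=[N-]
Why: O-methylation of the acid by the diazoalkane needs neither added acid nor base, so the epoxide and the cyclobutane are not touched.

Step 4
Reactants: 6 methyl ester; 7 tetrabromomethane
Product: 9 α-bromo methyl ester (Br and CO2Me on C1; one C1 epimer drawn), via lithium enolate 8 (not isolated)
Conditions: LiN(iPr)2 (1.1 equiv), THF, −78 °C; CBr4, −78 °C; H2O
Reagents that add atoms: tetrabromomethane, BrC(Br)(Br)Br
Why: Enolate bromination: the tetrasubstituted ester enolate takes bromine from CBr4 to give the tertiary bromide; the low temperature and the small excess of base are meant to keep the enolate and the amide from attacking the epoxide. Either face may be brominated, because C1 becomes planar in step 5.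

Step 5
Reactants: 9 α-bromo methyl ester
Product: 11 E enoate (eleven-membered ring; C3 cis to C11), via Z enoate 10 (not isolated)
Conditions: (Me3Si)3SiH (1.2 equiv, slow addition), azobisisobutyronitrile (AIBN, cat.), t-C12H25SH (10 mol%), PhH (0.005 M), 80 °C; then PhSSPh (10 mol%), AIBN (cat.), 80 °C
Reagents that add atoms: none
Why: Bromine abstraction from 9 by the silyl radical gives the planar tertiary α-ester radical at C1, which is a cyclobutylcarbinyl radical; β-scission of the ring-fusion bond C2–C5 releases the four-membered-ring strain and forms the C1=C2 enoate and a secondary radical at C5, so that the nine-membered and four-membered rings merge into the eleven-membered ring (a ring expansion by cleavage of the shared bond, not a cyclisation; the only new σ bond is C5–H). The closest known reaction type is the fragmentation of fused cyclobutylcarbinyl radicals to medium rings, and the step is the radical counterpart of the reverse of the biogenetic closure of the caryophyllene cyclobutane from the humulyl cation, which argues that the C1 orbital and the C2–C5 bond can align. Scission towards C3 would give a primary neopentyl-type radical and is disfavoured by radical stability and because C3 lies near the nodal plane when the C11–C1–C2–C5 ring torsion is large. The step needs ring opening to outrun hydrogen transfer to the C1 radical: the silane is kept dilute by slow addition, and the catalytic alkanethiol quenches the nucleophilic C5 radical quickly but the electrophilic C1 radical only slowly (polarity-reversal catalysis), the thiyl radical being returned to thiol by the silane; the fast quench at C5 should also suppress transannular hydrogen shifts. No stereocentre is created, and C8 and C9 are remote from both radical centres and are carried over from 1. The enoate is expected to emerge first as the ring-trans isomer 10, by analogy with the E double bonds of the humulene ring, and reversible addition of thiyl radicals to C2 should equilibrate it to the tiglate-type isomer 11; if a mixture remains it can be carried on, because both isomers give dienolate 12. Material that is merely reduced returns as ester 6 and can be re-brominated.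

Step 6
Reactants: 11 E enoate
Product: 13 α-phenylselanyl β,γ-unsaturated ester (SePh and CO2Me on C1; trans C2=C3; C1 epimers), via lithium dienolate 12 (not isolated)
Conditions: LiN(iPr)2 (1.1 equiv), (Me2N)3PO, THF, −78 °C; PhSeCl, −78 °C
Reagents that add atoms: benzeneselenenyl chloride, Cl[Se]c1ccccc1
Why: Only the C3 hydrogens are vinylogously acidic (C11–H is not conjugated to the carbonyl group), so γ-deprotonation gives the extended enolate, which the soft electrophile attacks at the α-carbon C1 (deconjugative α-selenenylation of a dienolate). The trans C2=C3 geometry follows from the two fully substituted neighbours C1 and C4; the configuration at C1 is not controlled and is lost again in step 7.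

Step 7
Reactants: 13 α-phenylselanyl β,γ-unsaturated ester
Product: 16 γ-hydroxy enoate (OH on C3; C3 epimers; C1=C2 isomers), via selenoxide 14 (not isolated), via selenenate ester 15 (not isolated)
Conditions: H2O2 (30% aq), pyridine, CH2Cl2, 0 °C to rt; crude product used at once
Reagents that add atoms: hydrogen peroxide, OO
Why: Oxidation at selenium triggers the [2,3]-sigmatropic shift of the allylic selenoxide, which is faster than syn-elimination, moves the oxygen to C3 and returns the double bond to C1=C2 in conjugation with the ester; hydrolysis of the selenenate frees the alcohol. Neither the C3 configuration nor the alkene geometry is relied on here, since both are settled in steps 8 and 9.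

Step 8
Reactants: 16 γ-hydroxy enoate
Product: 18 E oxo enoate (ketone at C3; C3 cis to C11), via Z oxo enoate 17 (not isolated)
Conditions: Dess–Martin periodinane, NaHCO3, CH2Cl2, 0 °C to rt; then PhSSPh (10 mol%), AIBN (cat.), PhH, 80 °C
Reagents that add atoms: none
Why: Periodinane oxidation converges both C3 epimers to a ketone that cannot enolise towards the quaternary C4. Reversible thiyl-radical addition at C2 then equilibrates the geometric isomers in the manner of the maleate-to-fumarate isomerisation; the isomer with the ketone trans to the ester and C3 cis to C11 is expected to predominate.

Step 9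
Reactants: 18 E oxo enoate
Product: 20 (3R)-hydroxy E enoate methyl ester, via B-alkoxy catecholborane 19 (not isolated)
Conditions: (S)-1-methyl-3,3-diphenyltetrahydro-1H,3H-pyrrolo[1,2-c][1,3,2]oxazaborole ((S)-Me-CBS, 0.5 equiv), catecholborane, PhMe, −78 °C; then MeOH, NaHCO3 (aq)
Reagents that add atoms: none
Why: Corey–Bakshi–Shibata reduction: the ketone should bind the catalyst boron on the side of the small alkenyl CH (C2), away from the fully substituted C4, and hydride is then delivered to the face that gives the 3R alcohol, in the same sense in which this catalyst reduces aryl and tert-alkyl methyl ketones. At −78 °C 1,2-reduction of the enone should outrun conjugate reduction, and the epoxide and the ester are inert to catecholborane.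

Step 10
Reactants: 20 (3R)-hydroxy E enoate methyl ester
Product: 22 (3R)-hydroxy E enoic acid, via lithium carboxylate 21 (not isolated)
Conditions: LiOH, THF/MeOH/H2O, rt to 40 °C; then phosphate buffer pH 4, 0 °C
Reagents that add atoms: lithium hydroxide, [Li+].[OH-]
Why: Saponification of the methyl ester; the E geometry keeps the C3 hydroxyl away from the carboxyl group so that no butenolide can form, and the epoxide should tolerate hydroxide and the mildly acidic buffer that liberates the acid.

Step 11
Reactants: 22 (3R)-hydroxy E enoic acid; 23 benzoyl chloride
Product: 25 target acid (3R-benzoate; E enoic acid; 8R,9R-epoxide), via mixed benzoic anhydride 24 (not isolated)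
Conditions: BzCl (3 equiv), pyridine, 4-(dimethylamino)pyridine (cat.), CH2Cl2, 0 °C to rt; then THF/H2O, NaHCO3, rt
Reagents that add atoms: benzoyl chloride, O=C(Cl)c1ccccc1
Why: Acylation of the hindered neopentylic alcohol under nucleophilic catalysis; the carboxyl group is acylated as well, and the mixed anhydride is cleaved on aqueous treatment at the less hindered benzoyl carbonyl, which returns the free acid while the secondary benzoate stays. C3 is not touched, so its configuration is retained.

## Compound list

1 | (−)-caryophyllene oxide: nine-membered ring (C1, C2, C5–C11) trans-fused to the cyclobutane C2–C3–C4–C5, gem-dimethyl on C4, methyl on C8, (8R,9R)-epoxide, exocyclic methylene C15 on C1 | C[C@@]12CC[C@@H]3[C@H](CC3(C)C)C(=C)CC[C@H]1O2 | starting material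
2 | B-alkyl-9-BBN borane: core of 1 with CH2–B(9-BBN) on C1, C1 epimers | C[C@@]12CC[C@@H]3[C@H](CC3(C)C)C(CB4C5CCCC4CCC5)CC[C@H]1O2 | intermediate
3 | primary alcohol: core of 1 with CH2OH on C1, C1 epimers | C[C@@]12CC[C@@H]3[C@H](CC3(C)C)C(CO)CC[C@H]1O2 | intermediate
4 | aldehyde: core of 1 with CHO on C1, C1 epimers | C[C@@]12CC[C@@H]3[C@H](CC3(C)C)C(C=O)CC[C@H]1O2 | intermediate
5 | carboxylic acid: core of 1 with CO2H on C1, C1 epimers | C[C@@]12CC[C@@H]3[C@H](CC3(C)C)C(C(=O)O)CC[C@H]1O2 | intermediate
6 | methyl ester: core of 1 with CO2Me on C1, C1 epimers | C[C@@]12CC[C@@H]3[C@H](CC3(C)C)C(C(=O)OC)CC[C@H]1O2 | intermediate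
7 | tetrabromomethane | BrC(Br)(Br)Br | starting material
8 | lithium ester enolate: C1=C15(OMe)OLi on the core of 1 | C[C@@]12CC[C@@H]3[C@H](CC3(C)C)C(=C(OC)O[Li])CC[C@H]1O2 | intermediate
9 | α-bromo methyl ester: core of 1 with Br and CO2Me on C1 (one C1 epimer drawn; the other serves equally) | C[C@@]12CC[C@@H]3[C@H](CC3(C)C)[C@](Br)(C(=O)OC)CC[C@H]1O2 | intermediate
10 | methyl (1Z,8R,9R)-8,9-epoxy-4,4,8-trimethylcycloundec-1-ene-1-carboxylate (C3 trans to C11) | CC1(C)CCC[C@@]2(C)O[C@@H]2CC/C(C(=O)OC)=C/C1 | intermediate
11 | methyl (1E,8R,9R)-8,9-epoxy-4,4,8-trimethylcycloundec-1-ene-1-carboxylate (C3 cis to C11) | CC1(C)CCC[C@@]2(C)O[C@@H]2CC/C(C(=O)OC)=C\C1 | intermediate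
12 | lithium dienolate of 11: C15(OMe)(OLi)=C1–C2=C3 with trans C2=C3 | CC1(C)/C=C/C(=C(OC)O[Li])CC[C@H]2O[C@]2(C)CCC1 | intermediate
13 | methyl (2E,8R,9R)-8,9-epoxy-4,4,8-trimethyl-1-(phenylselanyl)cycloundec-2-ene-1-carboxylate, C1 epimers | CC1(C)/C=C/C(C(=O)OC)([Se]c2ccccc2)CC[C@H]2O[C@]2(C)CCC1 | intermediate
14 | selenoxide of 13 | CC1(C)/C=C/C(C(=O)OC)([Se](=O)c2ccccc2)CC[C@H]2O[C@]2(C)CCC1 | intermediate
15 | selenenate ester: C3–O–SePh on the C1=C2 enoate, C3 epimers and alkene isomers | CC1(C)CCC[C@@]2(C)O[C@@H]2CCC(C(=O)OC)=CC1O[Se]c1ccccc1 | intermediate
16 | methyl (8R,9R)-8,9-epoxy-3-hydroxy-4,4,8-trimethylcycloundec-1-ene-1-carboxylate, C3 epimers and alkene isomers | CC1(C)CCC[C@@]2(C)O[C@@H]2CCC(C(=O)OC)=CC1O | intermediate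
17 | methyl (1Z,8R,9R)-8,9-epoxy-4,4,8-trimethyl-3-oxocycloundec-1-ene-1-carboxylate | CC1(C)CCC[C@@]2(C)O[C@@H]2CC/C(C(=O)OC)=C/C1=O | intermediate
18 | methyl (1E,8R,9R)-8,9-epoxy-4,4,8-trimethyl-3-oxocycloundec-1-ene-1-carboxylate | CC1(C)CCC[C@@]2(C)O[C@@H]2CC/C(C(=O)OC)=C\C1=O | intermediate
19 | B-alkoxy catecholborane of 20 (C3–O–B) | CC1(C)CCC[C@@]2(C)O[C@@H]2CC/C(C(=O)OC)=C\[C@H]1OB1Oc2ccccc2O1 | intermediate
20 | methyl (1E,3R,8R,9R)-8,9-epoxy-3-hydroxy-4,4,8-trimethylcycloundec-1-ene-1-carboxylate | CC1(C)CCC[C@@]2(C)O[C@@H]2CC/C(C(=O)OC)=C\[C@H]1O | intermediate
21 | lithium (1E,3R,8R,9R)-8,9-epoxy-3-hydroxy-4,4,8-trimethylcycloundec-1-ene-1-carboxylate | CC1(C)CCC[C@@]2(C)O[C@@H]2CC/C(C(=O)[O-])=C\[C@H]1O.[Li+] | intermediate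
22 | (1E,3R,8R,9R)-8,9-epoxy-3-hydroxy-4,4,8-trimethylcycloundec-1-ene-1-carboxylic acid | CC1(C)CCC[C@@]2(C)O[C@@H]2CC/C(C(=O)O)=C\[C@H]1O | intermediate
23 | benzoyl chloride | O=C(Cl)c1ccccc1 | starting material
24 | mixed benzoic anhydride of 25 (C15(=O)–O–C(=O)Ph, C3 benzoate) | CC1(C)CCC[C@@]2(C)O[C@@H]2CC/C(C(=O)OC(=O)c2ccccc2)=C\[C@H]1OC(=O)c1ccccc1 | intermediate
25 | (1E,3R,8R,9R)-3-(benzoyloxy)-8,9-epoxy-4,4,8-trimethylcycloundec-1-ene-1-carboxylic acid | CC1(C)CCC[C@@]2(C)O[C@@H]2CC/C(C(=O)O)=C\[C@H]1OC(=O)c1ccccc1 | target

## Step count and least certain steps

Total step count: 11. Longest linear sequence: 11 steps (1 to 25); 7 and 23 enter as single-step reagents, so the route is fully linear.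

**Step 5 (key step).** The most likely failure is hydrogen transfer to the C1 radical before the ring opens, because a tertiary ester-stabilised cyclobutylcarbinyl radical fragments slowly; this gives back ester 6. A second risk is a transannular hydrogen shift to the C5 radical from the C8 methyl group, which would open the epoxide. The thiyl equilibration may also stop at a mixture of 10 and 11. The fallback sets out from 9 and comes back at 11. It takes the hydrogen donor out of the ring-opening event: irradiation of 9 at high concentration with catalytic (Bu3Sn)2 in PhH (bromine-atom-transfer conditions) leaves the C1 radical no path other than fragmentation or recapture of bromine. The C5 radical then takes bromine from another molecule of 9 and gives the ring-opened C5-bromo enoate F1. Bu3SnH/AIBN reduces this unactivated secondary bromide, and the thiyl equilibration of step 5 delivers 11.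

**Step 6.** Deprotonation may be slow or misdirected, since the C3 hydrogens are neopentylic and lie trans to the ester. The dienolate carbon C1 may attack the epoxide carbon C9 across the ring, and selenium may end up on C3 by direct attack or by a 1,3-shift. The fallback sets out from 11 and comes back at 16 and uses no strong base. Irradiation of 11 at 254 nm with a catalytic amine base effects photodeconjugation through the dienol and gives the β,γ-unsaturated ester F2. NaHCO3-buffered mCPBA epoxidises its isolated trans C2=C3 bond to the β,γ-epoxy ester F3. DBU then removes the C1 hydrogen and opens the new epoxide by E1cB elimination to give 16.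

**Step 7.** The new C1=C2 bond may form mainly as the ring-trans isomer, in which the ester is cis to the C3 hydroxyl, and that isomer may lactonise to a bridged butenolide before it can be oxidised. Syn-elimination of the selenoxide towards C11 is a lesser risk. The fallback sets out from 11 and comes back at 18 without ever placing a free C3 alcohol next to the ester. The β,γ-unsaturated ester F2, made as in the fallback for step 6, is subjected to sensitised photooxygenation (O2, tetraphenylporphyrin, visible light). In this ene reaction the only allylic hydrogen is the one on C1, because C4 is quaternary, so oxygen arrives at C3 and the double bond moves to C1=C2, giving the γ-hydroperoxy enoate F4. Ac2O/pyridine dehydrates the hydroperoxide to the ketone, and the thiyl equilibration of step 8 gives 18.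

**Step 9.** Facial selectivity may be poor or reversed, because the conformational bias of the macrocycle may oppose the catalyst and because the assignment of C4 as the larger flank is an assumption; conjugate reduction of the doubly activated alkene is a further risk. The fallback sets out from 18 and comes back at 20 and relies on separation and recycling instead of catalyst control. Reduction with NaBH4 and CeCl3·7H2O in MeOH at −78 °C should give both C3 epimers, which are diastereomers because of C8 and C9 and can be separated by chromatography. The (3S)-hydroxy enoate F5 is re-oxidised with Dess–Martin periodinane to 18 and reduced again, and the (3R) epimer is 20.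

## Further compounds

F1 | step 5 | methyl (8R,9R)-5-bromo-8,9-epoxy-4,4,8-trimethylcycloundec-1-ene-1-carboxylate, C5 epimers and alkene isomers | CC1(C)C(Br)CC[C@@]2(C)O[C@@H]2CCC(C(=O)OC)=CC1
F2 | step 6 | methyl (2E,8R,9R)-8,9-epoxy-4,4,8-trimethylcycloundec-2-ene-1-carboxylate, C1 epimers | CC1(C)/C=C/C(C(=O)OC)CC[C@H]2O[C@]2(C)CCC1
F3 | step 6 | methyl (8R,9R)-2,3:8,9-diepoxy-4,4,8-trimethylcycloundecane-1-carboxylate, trans 2,3-epoxide, mixture at C1, C2 and C3 | CC1(C)C2OC2C(C(=O)OC)CC[C@H]2O[C@]2(C)CCC1
F4 | step 7 | methyl (8R,9R)-8,9-epoxy-3-hydroperoxy-4,4,8-trimethylcycloundec-1-ene-1-carboxylate, C3 epimers and alkene isomers | CC1(C)CCC[C@@]2(C)O[C@@H]2CCC(C(=O)OC)=CC1OO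
F5 | step 9 | methyl (1E,3S,8R,9R)-8,9-epoxy-3-hydroxy-4,4,8-trimethylcycloundec-1-ene-1-carboxylate | CC1(C)CCC[C@@]2(C)O[C@@H]2CC/C(C(=O)OC)=C\[C@@H]1O
A1 | alternative 1 | achiral eleven-membered dienone, C15 as tert-butyldimethylsilyl ether | CC1(C)CCC/C(C)=C/CC/C(CO[Si](C)(C)C(C)(C)C)=C\C1=O
A2 | alternative 1 | six–seven fused hydroxy mesylate (racemic, relative configuration drawn: trans ring fusion, mesylate antiperiplanar to C3–C8) | CC1(C)CCC[C@@]2(C)[C@H](OS(C)(=O)=O)CCC(CO[Si](C)(C)C(C)(C)C)=C[C@]12O
A3 | alternative 2 | eleven-membered diene (3R)-benzoate, 2-(trimethylsilyl)ethyl ester | CC1(C)CCC/C(C)=C/CC/C(C(=O)OCC[Si](C)(C)C)=C\[C@H]1OC(=O)c1ccccc1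
A4 | alternative 2 | acyclic bis(allylic bromide) with (3R)-benzoate, 2-(trimethylsilyl)ethyl ester | BrC/C(C(=O)OCC[Si](C)(C)C)=C\[C@@H](OC(=O)c1ccccc1)C(C)(C)CCC/C(C)=C/CBr
A5 | alternative 3 | eleven-membered epoxy dienol, 2-(trimethylsilyl)ethyl ester | CC1(C)/C=C/C[C@@]2(C)O[C@@H]2CC/C(C(=O)OCC[Si](C)(C)C)=C\[C@H]1O
A6 | alternative 3 | acyclic epoxy aldehyde with secondary prenyl-type allylic bromide (mixture at C6), 2-(trimethylsilyl)ethyl ester | CC(C)=CC(Br)C[C@@]1(C)O[C@@H]1CC/C(C(=O)OCC[Si](C)(C)C)=C\C=O
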